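Remark: the target has no stereocentre and no stereogenic double bond (the exocyclic C=C ends in a ring carbon with two identical CH=CH arms), and its aryl axes are taken as freely rotating, so it is achiral and needs no stereocontrol. ArB below stands for the 6-[2,4-bis(methoxymethoxy)phenyl]-3-({[tert-butyl(dimethyl)silyl]oxy}methyl)-2-{[4-(methoxymethoxy)phenyl]ethynyl}phenyl group.

**Retrosynthetic overview**

1. Selaginellin F ⇐ an aryl-bis(7-oxanorbornadien-1-yl)methanol: acid opens both oxygen bridges to phenols, the carbinol loses water to the quinone methide, and the MOM/TBS groups fall in the same pot.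
2. Both oxygenated six-membered rings ⇐ an aryl-di(2-furyl)methanol plus two molecules of trans-1,2-bis(phenylsulfonyl)ethene (acetylene equivalent) by a twofold [4+2]; the sulfonyl pairs are then removed reductively.
3. Enabling feature: in the cyclohexadienone ring the C=O carbon and the carbon bearing the exocyclic C=C are 1,4 with only CH between them, i.e. O–C(H)=CH–CH=C is a 2-furyl group whose oxygen becomes the carbonyl oxygen; the 4-hydroxyphenyl ring is the tautomeric twin of this ring, so one operation can build both.
4. The carbinol ⇐ the ring-B methyl benzoate + 2 × 2-furyllithium (two molecules of furan); the benzoate ⇐ (2-bromo-4-chlorophenyl)methanol by lithiation between Br and Cl, Sonogashira at C–Br and Suzuki at C–Cl.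
5. Ring order: the three benzenoid rings are bought; the two oxygenated rings are closed together in the key step as 7-oxanorbornenes and aromatised in the last step.

Key step: step 10

**Route**

Step 1
Reactants: 1 (2-bromo-4-chlorophenyl)methanol
Product: 2 tert-butyl[(2-bromo-4-chlorobenzyl)oxy]dimethylsilane
Conditions: TBSCl, imidazole, DMF, rt
Reagents that add atoms: tert-butyl(chloro)dimethylsilane, CC(C)(C)[Si](C)(C)Cl
Why: Standard silylation of a primary alcohol gives an ether that should survive amide base, Pd couplings, organolithium addition and buffered amalgam, and fall with methanolic acid at the end.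

Step 2
Reactants: 2 tert-butyl[(2-bromo-4-chlorobenzyl)oxy]dimethylsilane
Product: 4 methyl 2-bromo-3-({[tert-butyl(dimethyl)silyl]oxy}methyl)-6-chlorobenzoate, via aryllithium 3 (not isolated)
Conditions: LDA (commercial solution), THF, −78 °C; then cannulated into ClCO2Me, THF, −78 °C
Reagents that add atoms: methyl chloroformate, COC(=O)Cl
Why: Directed ortho-metalation should take the proton between Br and Cl (the most acidic one, and the thermodynamic sink, so no halogen dance is expected); the 2,6-dihaloaryllithium is stable to aryne formation at −78 °C and is acylated by inverse addition to excess chloroformate.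

Step 3
Reactants: 5 4-hydroxybenzaldehyde
Product: 6 4-(methoxymethoxy)benzaldehyde
Conditions: MOMCl, iPr2NEt, CH2Cl2, 0 °C → rt
Reagents that add atoms: chloromethyl methyl ether, COCCl
Why: O-Alkylation of the phenol gives an acetal that is stable to base, Pd and organolithium reagents and is cleaved by the final acid.

Step 4
Reactants: 6 4-(methoxymethoxy)benzaldehyde
Product: 7 1-ethynyl-4-(methoxymethoxy)benzene
Conditions: Ohira–Bestmann reagent, K2CO3, MeOH, rt
Reagents that add atoms: dimethyl (1-diazo-2-oxopropyl)phosphonate, CC(=O)C(=[N+]=[N-])P(=O)(OC)OC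
Why: Seyferth–Gilbert homologation in its Ohira–Bestmann form converts an aryl aldehyde into the terminal alkyne under mild base that leaves the MOM ether untouched.

Step 5
Reactants: 4 methyl 2-bromo-3-({[tert-butyl(dimethyl)silyl]oxy}methyl)-6-chlorobenzoate; 7 1-ethynyl-4-(methoxymethoxy)benzene
Product: 8 methyl 3-({[tert-butyl(dimethyl)silyl]oxy}methyl)-6-chloro-2-{[4-(methoxymethoxy)phenyl]ethynyl}benzoate
Conditions: PdCl2(PPh3)2 (5 mol %), CuI (5 mol %), Et3N, DMF, 70 °C
Reagents that add atoms: none
Why: Sonogashira coupling should occur only at C–Br, because a Pd/PPh3 catalyst does not insert into the C–Cl bond at this temperature and the ortho ester activates the hindered bromide.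

Step 6
Reactants: 9 4-bromobenzene-1,3-diol
Product: 10 1-bromo-2,4-bis(methoxymethoxy)benzene
Conditions: MOMCl (2.5 equiv), iPr2NEt, CH2Cl2, 0 °C → rt
Reagents that add atoms: chloromethyl methyl ether (two molecules are built in), COCCl
Why: Twofold O-alkylation protects both resorcinol hydroxyls as the same acid-labile acetals used elsewhere.

Step 7
Reactants: 10 1-bromo-2,4-bis(methoxymethoxy)benzene
Product: 11 2-[2,4-bis(methoxymethoxy)phenyl]-4,4,5,5-tetramethyl-1,3,2-dioxaborolane
Conditions: B2pin2, PdCl2(dppf) (3 mol %), KOAc, dioxane, 90 °C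
Reagents that add atoms: bis(pinacolato)diboron, CC1(C)OB(OC1(C)C)B1OC(C)(C)C(C)(C)O1
Why: Miyaura borylation of the electron-rich aryl bromide gives a pinacol boronate that resists protodeboronation better than the free ortho-alkoxy boronic acid.

Step 8
Reactants: 8 methyl 3-({[tert-butyl(dimethyl)silyl]oxy}methyl)-6-chloro-2-{[4-(methoxymethoxy)phenyl]ethynyl}benzoate; 11 2-[2,4-bis(methoxymethoxy)phenyl]-4,4,5,5-tetramethyl-1,3,2-dioxaborolane
Product: 12 methyl 6-[2,4-bis(methoxymethoxy)phenyl]-3-({[tert-butyl(dimethyl)silyl]oxy}methyl)-2-{[4-(methoxymethoxy)phenyl]ethynyl}benzoate (ArB–CO2Me)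
Conditions: Pd(OAc)2 (5 mol %), SPhos (10 mol %), K3PO4, dioxane/H2O, 90 °C
Reagents that add atoms: none
Why: Suzuki–Miyaura coupling with a dialkylbiarylphosphine ligand should engage the ester-activated aryl chloride and form the ortho-substituted biaryl, while the internal alkyne is inert to these conditions.

Step 9
Reactants: 12 ArB–CO2Me; 13 furan (6 equiv)
Product: 16 ArB-di(furan-2-yl)methanol, via 2-furyllithium 14 (not isolated), via aryl 2-furyl ketone 15 (not isolated)
Conditions: furan (6 equiv), n-BuLi (5 equiv), THF, 0 °C; then 12, −78 → 0 °C; H2O quench at 0 °C; Et3N-washed silica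
Reagents that add atoms: furan (second molecule of 13 that is built in), c1ccoc1
Why: Furan is lithiated at C2 by n-BuLi, and two molecules of the small 2-furyllithium should add to the ester in succession, one furan ring entering per addition, because the intermediate ketone is more electrophilic than the ester (double organolithium addition to an ester); the alkoxide is quenched cold before it can add to the ortho alkyne.

Step 10
Reactants: 16 ArB-di(furan-2-yl)methanol; 17 (E)-1,2-bis(phenylsulfonyl)ethene (3 equiv)
Product: 18 ArB-bis[5,6-bis(phenylsulfonyl)-7-oxabicyclo[2.2.1]hept-2-en-1-yl]methanol (trans-disulfonyl in each bicycle, mixture of diastereomers)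
Conditions: CH2Cl2, 40 °C, sealed tube
Reagents that add atoms: (E)-1,2-bis(phenylsulfonyl)ethene (second molecule of 17 that is built in), O=S(=O)(/C=C/S(=O)(=O)c1ccccc1)c1ccccc1
Why: Two successive concerted, normal-electron-demand Diels–Alder reactions join each electron-rich 2-alkylfuran (diene: furan C2 to C5) to one molecule of the doubly sulfonyl-activated alkene, so that each dienophile carbon bonds to a furan α-carbon and all four ring C–C bonds of the two future oxygenated rings are made in one three-component operation. The closest known reaction types are the cycloaddition of furan and 2-substituted furans with 1,2-bis(phenylsulfonyl)ethene as an acetylene equivalent and the twofold cycloaddition of 2,2-di(2-furyl)propane with maleimides, which shows that a fully substituted carbon on furan C2 does not block the reaction. Each new six-membered carbocycle closes by a suprafacial intermolecular [4+2] and is held as a 7-oxabicyclo[2.2.1]heptene in which the furan oxygen is the one-atom bridge between the future C–O carbon and the future ring carbon bonded to the central carbon. The eight new stereocentres (two bridgeheads and two sulfonyl carbons per bicycle) are not controlled and need not be, since steps 11 and 12 erase all of them. The step needs chemoselectivity for the furans over the diarylalkyne and the arenes, which the electron-poor dienophile secures because only the furans offer a high-lying diene HOMO (thermal intramolecular addition of the unactivated alkyne to a furan is not expected at 40 °C). Regiochemistry is moot because the dienophile is symmetric, and the excess of 17 drives the second addition.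

Step 11
Reactants: 18 ArB-bis[5,6-bis(phenylsulfonyl)-7-oxabicyclo[2.2.1]hept-2-en-1-yl]methanol
Product: 19 ArB-bis(7-oxabicyclo[2.2.1]hepta-2,5-dien-1-yl)methanol
Conditions: 6 % Na(Hg) (excess), Na2HPO4, MeOH/THF, −20 °C
Reagents that add atoms: none
Why: Julia-type reductive elimination of a vicinal disulfone should expel two sulfinates from each bicycle (sulfinate is a far better leaving group than the bridging alkoxide) to leave the CH=CH unit, under buffered low-temperature conditions that should not reduce an isolated diarylalkyne.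

Step 12
Reactants: 19 ArB-bis(7-oxabicyclo[2.2.1]hepta-2,5-dien-1-yl)methanol
Product: 22 selaginellin F, via bis-phenol carbinol 20 (not isolated), via protected quinone methide 21 (not isolated)
Conditions: CSA (10 mol %), CH2Cl2, 0 °C → rt; then HCl (1.25 M in MeOH), 40 °C; aq NaHCO3 work-up
Reagents that add atoms: none
Why: Acid-catalysed isomerisation of a 7-oxanorbornadiene to a phenol (C–O cleavage at the substituted bridgehead gives an arenium ion that loses the proton from the O-bearing carbon) should precede ionisation of the carbinol, which is easy only once two 4-hydroxyphenyl groups are present and then gives the quinone methide by loss of water; methanolic HCl finally cleaves the three MOM acetals and the silyl ether, and neutral work-up returns the open quinone methide.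

**Compound list**

1 | (2-bromo-4-chlorophenyl)methanol | OCc1ccc(Cl)cc1Br | starting material
2 | tert-butyl[(2-bromo-4-chlorobenzyl)oxy]dimethylsilane | CC(C)(C)[Si](C)(C)OCc1ccc(Cl)cc1Br | intermediate
3 | [2-bromo-3-({[tert-butyl(dimethyl)silyl]oxy}methyl)-6-chlorophenyl]lithium | CC(C)(C)[Si](C)(C)OCc1ccc(Cl)c([Li])c1Br | intermediate
4 | methyl 2-bromo-3-({[tert-butyl(dimethyl)silyl]oxy}methyl)-6-chlorobenzoate | COC(=O)c1c(Cl)ccc(CO[Si](C)(C)C(C)(C)C)c1Br | intermediate
5 | 4-hydroxybenzaldehyde | O=Cc1ccc(O)cc1 | starting material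
6 | 4-(methoxymethoxy)benzaldehyde | COCOc1ccc(C=O)cc1 | intermediate
7 | 1-ethynyl-4-(methoxymethoxy)benzene | COCOc1ccc(C#C)cc1 | intermediate
8 | methyl 3-({[tert-butyl(dimethyl)silyl]oxy}methyl)-6-chloro-2-{[4-(methoxymethoxy)phenyl]ethynyl}benzoate | COC(=O)c1c(Cl)ccc(CO[Si](C)(C)C(C)(C)C)c1C#Cc1ccc(OCOC)cc1 | intermediate
9 | 4-bromobenzene-1,3-diol | Oc1ccc(Br)c(O)c1 | starting material
10 | 1-bromo-2,4-bis(methoxymethoxy)benzene | COCOc1ccc(Br)c(OCOC)c1 | intermediate
11 | 2-[2,4-bis(methoxymethoxy)phenyl]-4,4,5,5-tetramethyl-1,3,2-dioxaborolane | COCOc1ccc(B2OC(C)(C)C(C)(C)O2)c(OCOC)c1 | intermediate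
12 | methyl 6-[2,4-bis(methoxymethoxy)phenyl]-3-({[tert-butyl(dimethyl)silyl]oxy}methyl)-2-{[4-(methoxymethoxy)phenyl]ethynyl}benzoate (ArB–CO2Me) | COC(=O)c1c(-c2ccc(OCOC)cc2OCOC)ccc(CO[Si](C)(C)C(C)(C)C)c1C#Cc1ccc(OCOC)cc1 | intermediate
13 | furan | c1ccoc1 | starting material
14 | 2-furyllithium | [Li]c1ccco1 | intermediate
15 | ArB 2-furyl ketone | O=C(c1ccco1)c1c(-c2ccc(OCOC)cc2OCOC)ccc(CO[Si](C)(C)C(C)(C)C)c1C#Cc1ccc(OCOC)cc1 | intermediate
16 | ArB-di(furan-2-yl)methanol | OC(c1ccco1)(c1ccco1)c1c(-c2ccc(OCOC)cc2OCOC)ccc(CO[Si](C)(C)C(C)(C)C)c1C#Cc1ccc(OCOC)cc1 | intermediate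
17 | (E)-1,2-bis(phenylsulfonyl)ethene | O=S(=O)(/C=C/S(=O)(=O)c1ccccc1)c1ccccc1 | starting material
18 | ArB-bis[5,6-bis(phenylsulfonyl)-7-oxabicyclo[2.2.1]hept-2-en-1-yl]methanol (mixture of diastereomers, carried on as such; no stereodescriptors are given because no stereocentre survives) | OC(C12C=CC(O1)C(S(=O)(=O)c1ccccc1)C2S(=O)(=O)c1ccccc1)(C12C=CC(O1)C(S(=O)(=O)c1ccccc1)C2S(=O)(=O)c1ccccc1)c1c(-c2ccc(OCOC)cc2OCOC)ccc(CO[Si](C)(C)C(C)(C)C)c1C#Cc1ccc(OCOC)cc1 | intermediate
19 | ArB-bis(7-oxabicyclo[2.2.1]hepta-2,5-dien-1-yl)methanol (no stereocentre) | OC(C12C=CC(O1)C=C2)(C12C=CC(O1)C=C2)c1c(-c2ccc(OCOC)cc2OCOC)ccc(CO[Si](C)(C)C(C)(C)C)c1C#Cc1ccc(OCOC)cc1 | intermediate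
20 | ArB-bis(4-hydroxyphenyl)methanol | OC(c1ccc(O)cc1)(c1ccc(O)cc1)c1c(-c2ccc(OCOC)cc2OCOC)ccc(CO[Si](C)(C)C(C)(C)C)c1C#Cc1ccc(OCOC)cc1 | intermediate
21 | 4-[ArB(4-hydroxyphenyl)methylidene]cyclohexa-2,5-dien-1-one | O=C1C=CC(=C(c2ccc(O)cc2)c2c(-c3ccc(OCOC)cc3OCOC)ccc(CO[Si](C)(C)C(C)(C)C)c2C#Cc2ccc(OCOC)cc2)C=C1 | intermediate
22 | selaginellin F, 4-[{6-(2,4-dihydroxyphenyl)-3-(hydroxymethyl)-2-[(4-hydroxyphenyl)ethynyl]phenyl}(4-hydroxyphenyl)methylidene]cyclohexa-2,5-dien-1-one | O=C1C=CC(=C(c2ccc(O)cc2)c2c(-c3ccc(O)cc3O)ccc(CO)c2C#Cc2ccc(O)cc2)C=C1 | target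

**Step count and risks**

Total step count: 12. Longest linear sequence: 8 steps (1, 2, 5, 8, 9, 10, 11, 12).

The three steps most likely to fail:

Step 10. The two cycloadditions take place at furans that carry a fully substituted carbon, so they may be slow and reversible, and cycloreversion or arrest at the mono-adduct may dominate. The fallback drops the furan annulation and sets out from 12. 1-Bromo-4-(methoxymethoxy)benzene is lithiated (n-BuLi, THF, −78 °C) to [4-(methoxymethoxy)phenyl]lithium F1. Two molecules of F1 are added to 12 to give ArB-bis[4-(methoxymethoxy)phenyl]methanol F2. Methanolic HCl (40 °C) then ionises the carbinol, removes the five acetals and the silyl ether, and returns to the route at 22.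

Step 11. Electron transfer from the amalgam may also reach the diarylalkyne (over-reduction), or the bridges may open before the sulfinates are lost. The fallback unveils the CH=CH units without a reductant and sets out from 16. Cycloaddition of 16 with two molecules of (E)-trimethyl[2-(phenylsulfonyl)vinyl]silane (toluene, 80 °C, or high pressure) gives the bis(β-silyl sulfone) adduct F3. Bu4NF in THF then triggers β-elimination of fluorosilane and sulfinate in each bicycle and also cleaves the silyl ether, giving {6-[2,4-bis(methoxymethoxy)phenyl]-3-(hydroxymethyl)-2-{[4-(methoxymethoxy)phenyl]ethynyl}phenyl}bis(7-oxabicyclo[2.2.1]hepta-2,5-dien-1-yl)methanol F4. The acid treatment of step 12 converts F4 into 22, where the fallback rejoins the route.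

Step 9. The first addition to the doubly ortho-substituted ester may stall, or the sequence may stop at the ketone. The fallback builds the carbinol stepwise through the aldehyde and sets out from 12. DIBAL-H (CH2Cl2, −78 °C → 0 °C) gives the benzylic alcohol ArB–CH2OH F5, and MnO2 (CH2Cl2) gives the aldehyde ArB–CHO F6. 2-Furyllithium 14 adds to the unhindered aldehyde to give the secondary carbinol ArB-(furan-2-yl)methanol F7 (racemic). MnO2 oxidises F7 to ketone 15, which is isolated this time. A second addition of 14 (CeCl3, THF, −78 °C) returns to the route at 16.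

Further compounds
F1 | step 10 | [4-(methoxymethoxy)phenyl]lithium | [Li]c1ccc(OCOC)cc1
F2 | step 10 | ArB-bis[4-(methoxymethoxy)phenyl]methanol | OC(c1ccc(OCOC)cc1)(c1ccc(OCOC)cc1)c1c(-c2ccc(OCOC)cc2OCOC)ccc(CO[Si](C)(C)C(C)(C)C)c1C#Cc1ccc(OCOC)cc1
F3 | step 11 | ArB-bis[5-(phenylsulfonyl)-6-(trimethylsilyl)-7-oxabicyclo[2.2.1]hept-2-en-1-yl]methanol (regio- and stereoisomer mixture, drawn with the sulfonyl group remote from the substituted bridgehead) | OC(C12C=CC(O1)C(S(=O)(=O)c1ccccc1)C2[Si](C)(C)C)(C12C=CC(O1)C(S(=O)(=O)c1ccccc1)C2[Si](C)(C)C)c1c(-c2ccc(OCOC)cc2OCOC)ccc(CO[Si](C)(C)C(C)(C)C)c1C#Cc1ccc(OCOC)cc1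
F4 | step 11 | {6-[2,4-bis(methoxymethoxy)phenyl]-3-(hydroxymethyl)-2-{[4-(methoxymethoxy)phenyl]ethynyl}phenyl}bis(7-oxabicyclo[2.2.1]hepta-2,5-dien-1-yl)methanol | OC(C12C=CC(O1)C=C2)(C12C=CC(O1)C=C2)c1c(-c2ccc(OCOC)cc2OCOC)ccc(CO)c1C#Cc1ccc(OCOC)cc1
F5 | step 9 | ArB–CH2OH | OCc1c(-c2ccc(OCOC)cc2OCOC)ccc(CO[Si](C)(C)C(C)(C)C)c1C#Cc1ccc(OCOC)cc1
F6 | step 9 | ArB–CHO | O=Cc1c(-c2ccc(OCOC)cc2OCOC)ccc(CO[Si](C)(C)C(C)(C)C)c1C#Cc1ccc(OCOC)cc1
F7 | step 9 | ArB-(furan-2-yl)methanol (racemic) | OC(c1ccco1)c1c(-c2ccc(OCOC)cc2OCOC)ccc(CO[Si](C)(C)C(C)(C)C)c1C#Cc1ccc(OCOC)cc1
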